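## Retrosynthetic overview

1. Carbons are numbered C1 (carboxyl) to C22 (furanone methyl). The acid comes from a C1 primary alcohol by selective oxidation after global desilylation.
2. The C7–C8 bond is cut last: oxidative C–H alkenylation of a C1–C7 dihydropyran (C7 still CH2) with a C8–C22 alkenyltrifluoroborate, giving the 2,6-trans ring (proposed new step).
3. The dihydropyran ring is made first in the western branch by a Brønsted-acid (IDPi) organocatalytic hetero-Diels–Alder reaction of a C1–C3 aldehyde with 2-ethylbutadiene.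
4. The furanone ring is made in the eastern branch before the union, by cyclisation of an α'-hydroxy ynone that comes from a syn-glycolate boron aldol (C17–C18).
5. C15–C16 comes from an L-proline cross-aldol, C13–C14 from a phosphoric-acid crotylboration, and C10 from a chiral-diol allylboration of pent-3-yn-2-one.

Assumption: each antipode named for a chiral catalyst follows its closest published substrates and would be exchanged if a model run showed the opposite sense; in step 4 the diol enantiomer that gives 10 is chosen by such a run. 2-Allyl-1,3,2-dioxaborinane and prop-1-ynylmagnesium bromide are taken as purchasable.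

## Route

Step 1
Reactants: 1 2-methylidenebutanal (2-ethylacrolein); 2 methyltriphenylphosphonium bromide
Product: 4 2-ethylbuta-1,3-diene, via ylide 3 (not isolated)
Conditions: KOtBu, tetraglyme, 0 °C to rt; product distilled from the pot
Reagents that add atoms: none
Why: Wittig methylenation of the enal carbonyl by the non-stabilised ylide gives the volatile 2-substituted diene, which is separated from the phosphine oxide by distillation.

Step 2
Reactants: 5 tert-butyldimethyl(prop-2-en-1-yloxy)silane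
Product: 6 (2S)-3-[(tert-butyldimethylsilyl)oxy]-2-methylpropanal
Conditions: Rh(acac)(CO)2 (0.5 mol%), (R,R,R)-BisDiazaphos (0.55 mol%), CO/H2 (1:1, 10 bar), THF, 40 °C
Reagents that add atoms: carbon monoxide [C-]#[O+]
Why: Rhodium-catalysed asymmetric hydroformylation places the formyl group on the internal carbon and sets C2, the first stereocentre of this branch, by enantioface-selective hydride insertion, the linear aldehyde being the separable minor regioisomer.

Step 3
Reactants: 6 (2S)-3-[(tert-butyldimethylsilyl)oxy]-2-methylpropanal; 4 2-ethylbuta-1,3-diene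
Product: 7 tert-butyl{[(2S)-2-[(2R)-4-ethyl-3,6-dihydro-2H-pyran-2-yl]propyl]oxy}dimethylsilane
Conditions: (S,S)-IDPi (N-triflyl imidodiphosphorimidate on 3,3'-diaryl-BINOL backbones, 3 mol%), 5 Å MS, methylcyclohexane, −40 °C, diene 3 equiv
Reagents that add atoms: none
Why: Organocatalytic hetero-Diels–Alder reaction in which the confined chiral anion pairs with the protonated aldehyde and exposes one carbonyl face, the diene attacks through its C1 terminus (tertiary allyl cation character) so the ethyl group ends at ring position 4, and catalyst control sets C3 as R, anti to the C2 methyl.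

Step 4
Reactants: 8 pent-3-yn-2-one; 9 2-(prop-2-en-1-yl)-1,3,2-dioxaborinane
Product: 10 (4S)-4-methylhept-1-en-5-yn-4-ol
Conditions: the appropriate enantiomer of 3,3'-Br2-BINOL (5 mol%), t-BuOH (2 equiv), toluene, rt; aqueous work-up
Reagents that add atoms: none
Why: Chiral-diol-catalysed asymmetric allylboration of a ketone, in which the BINOL-exchanged allylboronate adds through a closed chair transition state that tells the alkynyl from the methyl group and sets the tertiary carbinol C10 as S, the first stereocentre of the eastern branch.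

Step 5
Reactants: 10 (4S)-4-methylhept-1-en-5-yn-4-ol
Product: 11 triethyl{[(4S)-4-methylhept-1-en-5-yn-4-yl]oxy}silane
Conditions: TESOTf, 2,6-lutidine, CH2Cl2, −78 to 0 °C
Reagents that add atoms: triethylsilyl triflate CC[Si](CC)(CC)OS(=O)(=O)C(F)(F)F
Why: Silylation of the tertiary alcohol with a silyl triflate blocks lactol formation once C13 becomes an aldehyde and survives all steps up to the final fluoride treatment.

Step 6
Reactants: 11 triethyl{[(4S)-4-methylhept-1-en-5-yn-4-yl]oxy}silane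
Product: 13 (4S)-4-methyl-4-[(triethylsilyl)oxy]hept-5-yn-1-ol, via alkylborane 12 (not isolated)
Conditions: 9-BBN (1.1 equiv), THF, 0 °C to rt; then NaOH, H2O2, 0 °C
Reagents that add atoms: hydrogen peroxide OO
Why: Anti-Markovnikov hydroboration–oxidation, in which 9-BBN takes the terminal alkene far faster than the internal alkyne flanked by the quaternary centre.

Step 7
Reactants: 13 (4S)-4-methyl-4-[(triethylsilyl)oxy]hept-5-yn-1-ol
Product: 14 (4S)-4-methyl-4-[(triethylsilyl)oxy]hept-5-ynal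
Conditions: PhI(OAc)2 (1.1 equiv), TEMPO (10 mol%), CH2Cl2, rt
Reagents that add atoms: none
Why: Oxoammonium (TEMPO) oxidation stops cleanly at the aldehyde and leaves the alkyne and the silyl ether untouched.

Step 8
Reactants: 14 (4S)-4-methyl-4-[(triethylsilyl)oxy]hept-5-ynal; 15 (E)-2-(but-2-en-1-yl)-4,4,5,5-tetramethyl-1,3,2-dioxaborolane
Product: 16 (3R,4S,7S)-3,7-dimethyl-7-[(triethylsilyl)oxy]dec-1-en-8-yn-4-ol
Conditions: (R)-TRIP phosphoric acid (5 mol%), toluene, −30 °C; aqueous work-up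
Reagents that add atoms: none
Why: Chiral phosphoric acid-catalysed crotylboration, in which the (E)-crotyl geometry gives the 13,14-anti product through a chair transition state and the catalyst, hydrogen-bonded to the boronate oxygen and the formyl hydrogen, sets C13 (S) and C14 (R) on an aldehyde with no α-stereocentre.

Step 9
Reactants: 16 (3R,4S,7S)-3,7-dimethyl-7-[(triethylsilyl)oxy]dec-1-en-8-yn-4-ol
Product: 17 (3R,4S,7S)-4-methoxy-3,7-dimethyl-7-[(triethylsilyl)oxy]dec-1-en-8-yne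
Conditions: NaH, MeI, THF/DMF (4:1), 0 °C to rt
Reagents that add atoms: iodomethane CI
Why: Williamson etherification installs the C13 methyl ether at the only free hydroxyl.

Step 10
Reactants: 17 (3R,4S,7S)-4-methoxy-3,7-dimethyl-7-[(triethylsilyl)oxy]dec-1-en-8-yne
Product: 19 (2S,3S,6S)-3-methoxy-2,6-dimethyl-6-[(triethylsilyl)oxy]non-7-ynal, via ozonide 18 (not isolated)
Conditions: O3, CH2Cl2, −78 °C (Sudan Red 7B end point); then PPh3, −78 °C to rt
Reagents that add atoms: ozone [O-][O+]=O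
Why: Ozonolysis with reductive work-up cleaves the terminal alkene much faster than the hindered internal alkyne and gives the α-methyl aldehyde (C15) without touching C14.

Step 11
Reactants: 19 (2S,3S,6S)-3-methoxy-2,6-dimethyl-6-[(triethylsilyl)oxy]non-7-ynal; 20 propanal
Product: 22 (2S,3S,4S,5S,8S)-5-methoxy-2,4,8-trimethyl-3,8-bis[(triethylsilyl)oxy]undec-9-ynal, via hydroxy aldehyde 21 (not isolated)
Conditions: L-proline (20 mol%), DMF, 4 °C, propanal (2 equiv) added over 24 h; then imidazole, TESCl, 0 °C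
Reagents that add atoms: chlorotriethylsilane CC[Si](Cl)(CC)CC
Why: Proline-catalysed enamine cross-aldol (Houk–List transition state) of the propanal (E)-enamine with the α-branched acceptor gives the 15,16-anti aldol with C15 and C16 fixed by the catalyst (anti to C14, against the weak Felkin bias), and in-flask silylation traps the labile β-hydroxy aldehyde.

Step 12
Reactants: 23 2-chloro-N-methoxy-N-methylacetamide; 24 (4-methoxyphenyl)methanol
Product: 25 N-methoxy-2-[(4-methoxyphenyl)methoxy]-N-methylacetamide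
Conditions: NaH, Bu4NI (cat.), THF, 0 °C to rt
Reagents that add atoms: none
Why: Williamson ether synthesis on the activated α-chloro amide gives the PMB-protected glycolic Weinreb amide.

Step 13
Reactants: 25 N-methoxy-2-[(4-methoxyphenyl)methoxy]-N-methylacetamide; 26 prop-1-yn-1-ylmagnesium bromide
Product: 27 1-[(4-methoxyphenyl)methoxy]pent-3-yn-2-one
Conditions: THF, 0 °C; aq. NH4Cl
Reagents that add atoms: none
Why: Weinreb ketone synthesis, in which the chelated tetrahedral adduct prevents over-addition and releases the ynone on work-up.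

Step 14
Reactants: 27 1-[(4-methoxyphenyl)methoxy]pent-3-yn-2-one; 22 (2S,3S,4S,5S,8S)-5-methoxy-2,4,8-trimethyl-3,8-bis[(triethylsilyl)oxy]undec-9-ynal
Product: 29 (5R,6S,7R,8R,9S,10S,13S)-6-hydroxy-10-methoxy-5-[(4-methoxyphenyl)methoxy]-7,9,13-trimethyl-8,13-bis[(triethylsilyl)oxy]hexadeca-2,14-diyn-4-one, via boron enolate 28 (not isolated)
Conditions: 27 (1.5 equiv), Bu2BOTf, iPr2NEt, CH2Cl2, −78 °C, 1 h; then 22, −78 to −20 °C; pH 7 buffer/MeOH
Reagents that add atoms: none
Why: Boron-mediated syn-glycolate aldol, in which the (Z)-enolate reacts through a Zimmerman–Traxler chair to give the 17,18-syn diol pattern and, as (Z)-enolates do with α-methyl aldehydes, adds anti-Felkin (16,17-anti), setting C17 (S) and C18 (R).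

Step 15
Reactants: 29 (5R,6S,7R,8R,9S,10S,13S)-6-hydroxy-10-methoxy-5-[(4-methoxyphenyl)methoxy]-7,9,13-trimethyl-8,13-bis[(triethylsilyl)oxy]hexadeca-2,14-diyn-4-one
Product: 30 (5R,6S,7S,8S,9S,10S,13S)-10-methoxy-5-[(4-methoxyphenyl)methoxy]-7,9,13-trimethyl-6,8,13-tris[(triethylsilyl)oxy]hexadeca-2,14-diyn-4-one
Conditions: TESOTf, 2,6-lutidine, CH2Cl2, −78 °C
Reagents that add atoms: triethylsilyl triflate CC[Si](CC)(CC)OS(=O)(=O)C(F)(F)F
Why: Low-temperature silylation caps the C17 hydroxyl so that only the C18 oxygen can later cyclise onto the ynone.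

Step 16
Reactants: 30 (5R,6S,7S,8S,9S,10S,13S)-10-methoxy-5-[(4-methoxyphenyl)methoxy]-7,9,13-trimethyl-6,8,13-tris[(triethylsilyl)oxy]hexadeca-2,14-diyn-4-one
Product: 32 (2R)-5-methyl-2-[(1S,2S,3S,4S,5S,8S)-5-methoxy-2,4,8-trimethyl-1,3,8-tris[(triethylsilyl)oxy]undec-9-yn-1-yl]furan-3(2H)-one, via hydroxy ynone 31 (not isolated)
Conditions: DDQ (1.3 equiv), CH2Cl2/pH 7 buffer (10:1), 0 °C; filter through NaHCO3/Na2SO4; then AuCl3 (2 mol%), CH2Cl2, rt
Reagents that add atoms: none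
Why: Oxidative PMB cleavage unmasks the α'-hydroxy ynone, which closes the furanone ring by gold-catalysed 5-endo-dig oxa-cyclisation of O18 onto C21 under neutral conditions that leave the C18 stereocentre untouched.

Step 17
Reactants: 32 (2R)-5-methyl-2-[(1S,2S,3S,4S,5S,8S)-5-methoxy-2,4,8-trimethyl-1,3,8-tris[(triethylsilyl)oxy]undec-9-yn-1-yl]furan-3(2H)-one
Product: 34 potassium trifluoro[(2Z,4S,7S,8S,9S,10S,11S)-7-methoxy-4,8,10-trimethyl-11-[(2R)-5-methyl-3-oxo-2,3-dihydrofuran-2-yl]-4,9,11-tris[(triethylsilyl)oxy]undec-2-en-2-yl]borate, via alkenyl pinacol boronate 33 (not isolated)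
Conditions: HBpin (2.5 equiv), RhCl(CO)(PPh3)2 (3 mol%), CH2Cl2, rt; then KHF2 (4 equiv), MeOH/H2O, 0 °C, 20 min
Reagents that add atoms: pinacolborane CC1(C)OBOC1(C)C; potassium hydrogen difluoride [K+].F.[F-]
Why: Rhodium-catalysed syn-hydroboration puts boron on the less hindered methyl-bearing alkyne carbon (C8), away from quaternary C10, which fixes the alkene geometry needed later, and brief KHF2 treatment gives the bench-stable trifluoroborate while the vinylogous-ester carbonyl is inert to pinacolborane.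

Step 18
Reactants: 7 tert-butyl{[(2S)-2-[(2R)-4-ethyl-3,6-dihydro-2H-pyran-2-yl]propyl]oxy}dimethylsilane; 34 potassium trifluoro[(2Z,4S,7S,8S,9S,10S,11S)-7-methoxy-4,8,10-trimethyl-11-[(2R)-5-methyl-3-oxo-2,3-dihydrofuran-2-yl]-4,9,11-tris[(triethylsilyl)oxy]undec-2-en-2-yl]borate
Product: 36 (2R)-2-[(1S,2S,3S,4S,5S,8S,9E)-10-[(2R,6R)-6-[(2S)-1-[(tert-butyldimethylsilyl)oxy]propan-2-yl]-4-ethyl-5,6-dihydro-2H-pyran-2-yl]-5-methoxy-2,4,8-trimethyl-1,3,8-tris[(triethylsilyl)oxy]undec-9-en-1-yl]-5-methylfuran-3(2H)-one, via oxocarbenium ion 35 (not isolated)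
Conditions: 7 (1.3 equiv), 34 (1.0 equiv), LiClO4 (2 equiv), 2,6-dichloropyridine (2 equiv), 4 Å MS, MeCN, −30 °C; DDQ (1.1 equiv) in MeCN added over 1 h; then 0 °C
Reagents that add atoms: none
Why: Proposed new method: a cross-dehydrogenative C–H alkenylation in which DDQ abstracts hydride from the only C–H of 7 that is both allylic and α to oxygen (the future C7) to give the conjugated oxocarbenium ion 35, which is captured as it forms by ipso attack of the alkenyltrifluoroborate with retention of alkene geometry, the nucleophile entering pseudo-axially on the half-chair anti to the pseudo-equatorial side chain at C3 so that the 2,6-trans (7R) ether results; the closest known chemistry is the DDQ-mediated oxidative coupling of chromenes, isochromans and allylic ethers with trifluoroborates or π-nucleophiles and the trans-selective Ferrier-type C-glycosylation, neither shown on a non-benzannulated 3,6-dihydro-2H-pyran with a hindered trisubstituted alkenyltrifluoroborate, and slow addition of a slight deficit of DDQ protects the more oxidisable bis-allylic product.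

Step 19
Reactants: 36 (2R)-2-[(1S,2S,3S,4S,5S,8S,9E)-10-[(2R,6R)-6-[(2S)-1-[(tert-butyldimethylsilyl)oxy]propan-2-yl]-4-ethyl-5,6-dihydro-2H-pyran-2-yl]-5-methoxy-2,4,8-trimethyl-1,3,8-tris[(triethylsilyl)oxy]undec-9-en-1-yl]-5-methylfuran-3(2H)-one
Product: 37 (2R)-2-[(1S,2S,3R,4R,5S,8S,9E)-10-[(2R,6R)-4-ethyl-6-[(2S)-1-hydroxypropan-2-yl]-5,6-dihydro-2H-pyran-2-yl]-1,3,8-trihydroxy-5-methoxy-2,4,8-trimethylundec-9-en-1-yl]-5-methylfuran-3(2H)-one
Conditions: HF·pyridine, excess pyridine, THF, 0 °C to rt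
Reagents that add atoms: none
Why: Buffered fluoride desilylation removes the three triethylsilyl ethers and the primary TBS ether without base (no C18 epimerisation or retro-aldol) and without strong acid (the bis-allylic ring ether and the tertiary allylic alcohol survive).

Step 20
Reactants: 37 (2R)-2-[(1S,2S,3R,4R,5S,8S,9E)-10-[(2R,6R)-4-ethyl-6-[(2S)-1-hydroxypropan-2-yl]-5,6-dihydro-2H-pyran-2-yl]-1,3,8-trihydroxy-5-methoxy-2,4,8-trimethylundec-9-en-1-yl]-5-methylfuran-3(2H)-one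
Product: 39 (2R)-2-[(2R,6R)-4-ethyl-6-[(2E,4S,7S,8R,9R,10S,11S)-4,9,11-trihydroxy-7-methoxy-4,8,10-trimethyl-11-[(2R)-5-methyl-3-oxo-2,3-dihydrofuran-2-yl]undec-2-en-2-yl]-3,6-dihydro-2H-pyran-2-yl]propanoic acid, via aldehyde 38 (not isolated)
Conditions: TEMPO (20 mol%), PhI(OAc)2 (2.5 equiv), MeCN/pH 7 buffer (1:1), 0 °C to rt
Reagents that add atoms: water O
Why: Oxoammonium (TEMPO) oxidation is selective for the unhindered primary alcohol over the hindered secondary and the tertiary alcohols, and in aqueous medium the aldehyde hydrate is oxidised on to the carboxylic acid without epimerising C2.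

## Compound list

1 | 2-methylidenebutanal (2-ethylacrolein) | CCC(=C)C=O | starting material
2 | methyltriphenylphosphonium bromide | C[P+](c1ccccc1)(c1ccccc1)c1ccccc1.[Br-] | starting material
3 | methylidenetriphenylphosphorane | C=P(c1ccccc1)(c1ccccc1)c1ccccc1 | intermediate
4 | 2-ethylbuta-1,3-diene | CCC(=C)C=C | intermediate
5 | tert-butyldimethyl(prop-2-en-1-yloxy)silane | C=CCO[Si](C)(C)C(C)(C)C | starting material
6 | (2S)-3-[(tert-butyldimethylsilyl)oxy]-2-methylpropanal | O=C[C@@H](C)CO[Si](C)(C)C(C)(C)C | intermediate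
7 | tert-butyl{[(2S)-2-[(2R)-4-ethyl-3,6-dihydro-2H-pyran-2-yl]propyl]oxy}dimethylsilane | CCC1=CCO[C@@H]([C@@H](C)CO[Si](C)(C)C(C)(C)C)C1 | intermediate
8 | pent-3-yn-2-one | CC#CC(C)=O | starting material
9 | 2-(prop-2-en-1-yl)-1,3,2-dioxaborinane | C=CCB1OCCCO1 | starting material
10 | (4S)-4-methylhept-1-en-5-yn-4-ol | CC#C[C@@](C)(O)CC=C | intermediate
11 | triethyl{[(4S)-4-methylhept-1-en-5-yn-4-yl]oxy}silane | CC#C[C@@](C)(O[Si](CC)(CC)CC)CC=C | intermediate
12 | 9-[(4S)-4-methyl-4-[(triethylsilyl)oxy]hept-5-yn-1-yl]-9-borabicyclo[3.3.1]nonane | CC#C[C@@](C)(O[Si](CC)(CC)CC)CCCB1C2CCCC1CCC2 | intermediate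
13 | (4S)-4-methyl-4-[(triethylsilyl)oxy]hept-5-yn-1-ol | CC#C[C@@](C)(O[Si](CC)(CC)CC)CCCO | intermediate
14 | (4S)-4-methyl-4-[(triethylsilyl)oxy]hept-5-ynal | CC#C[C@@](C)(O[Si](CC)(CC)CC)CCC=O | intermediate
15 | (E)-2-(but-2-en-1-yl)-4,4,5,5-tetramethyl-1,3,2-dioxaborolane | C/C=C/CB1OC(C)(C)C(C)(C)O1 | starting material
16 | (3R,4S,7S)-3,7-dimethyl-7-[(triethylsilyl)oxy]dec-1-en-8-yn-4-ol | CC#C[C@@](C)(O[Si](CC)(CC)CC)CC[C@H](O)[C@H](C)C=C | intermediate
17 | (3R,4S,7S)-4-methoxy-3,7-dimethyl-7-[(triethylsilyl)oxy]dec-1-en-8-yne | CC#C[C@@](C)(O[Si](CC)(CC)CC)CC[C@H](OC)[C@H](C)C=C | intermediate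
18 | 1,2,4-trioxolane (ozonide) of 17, ring carbon epimers | CC#C[C@@](C)(O[Si](CC)(CC)CC)CC[C@H](OC)[C@H](C)C1OCOO1 | intermediate
19 | (2S,3S,6S)-3-methoxy-2,6-dimethyl-6-[(triethylsilyl)oxy]non-7-ynal | CC#C[C@@](C)(O[Si](CC)(CC)CC)CC[C@H](OC)[C@H](C)C=O | intermediate
20 | propanal | CCC=O | starting material
21 | (2S,3S,4R,5S,8S)-3-hydroxy-5-methoxy-2,4,8-trimethyl-8-[(triethylsilyl)oxy]undec-9-ynal | CC#C[C@@](C)(O[Si](CC)(CC)CC)CC[C@H](OC)[C@H](C)[C@H](O)[C@H](C)C=O | intermediate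
22 | (2S,3S,4S,5S,8S)-5-methoxy-2,4,8-trimethyl-3,8-bis[(triethylsilyl)oxy]undec-9-ynal | CC#C[C@@](C)(O[Si](CC)(CC)CC)CC[C@H](OC)[C@H](C)[C@H](O[Si](CC)(CC)CC)[C@H](C)C=O | intermediate
23 | 2-chloro-N-methoxy-N-methylacetamide | CON(C)C(=O)CCl | starting material
24 | (4-methoxyphenyl)methanol | COc1ccc(CO)cc1 | starting material
25 | N-methoxy-2-[(4-methoxyphenyl)methoxy]-N-methylacetamide | CON(C)C(=O)COCc1ccc(OC)cc1 | intermediate
26 | prop-1-yn-1-ylmagnesium bromide | CC#C[Mg]Br | starting material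
27 | 1-[(4-methoxyphenyl)methoxy]pent-3-yn-2-one | CC#CC(=O)COCc1ccc(OC)cc1 | intermediate
28 | (Z)-dibutylboron enolate of 27 | CCCCB(CCCC)O/C(C#CC)=C\OCc1ccc(OC)cc1 | intermediate
29 | (5R,6S,7R,8R,9S,10S,13S)-6-hydroxy-10-methoxy-5-[(4-methoxyphenyl)methoxy]-7,9,13-trimethyl-8,13-bis[(triethylsilyl)oxy]hexadeca-2,14-diyn-4-one | CC#C[C@@](C)(O[Si](CC)(CC)CC)CC[C@H](OC)[C@H](C)[C@H](O[Si](CC)(CC)CC)[C@H](C)[C@H](O)[C@@H](OCc1ccc(OC)cc1)C(=O)C#CC | intermediate
30 | (5R,6S,7S,8S,9S,10S,13S)-10-methoxy-5-[(4-methoxyphenyl)methoxy]-7,9,13-trimethyl-6,8,13-tris[(triethylsilyl)oxy]hexadeca-2,14-diyn-4-one | CC#C[C@@](C)(O[Si](CC)(CC)CC)CC[C@H](OC)[C@H](C)[C@H](O[Si](CC)(CC)CC)[C@H](C)[C@H](O[Si](CC)(CC)CC)[C@@H](OCc1ccc(OC)cc1)C(=O)C#CC | intermediate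
31 | (5R,6S,7S,8S,9S,10S,13S)-5-hydroxy-10-methoxy-7,9,13-trimethyl-6,8,13-tris[(triethylsilyl)oxy]hexadeca-2,14-diyn-4-one | CC#C[C@@](C)(O[Si](CC)(CC)CC)CC[C@H](OC)[C@H](C)[C@H](O[Si](CC)(CC)CC)[C@H](C)[C@H](O[Si](CC)(CC)CC)[C@@H](O)C(=O)C#CC | intermediate
32 | (2R)-5-methyl-2-[(1S,2S,3S,4S,5S,8S)-5-methoxy-2,4,8-trimethyl-1,3,8-tris[(triethylsilyl)oxy]undec-9-yn-1-yl]furan-3(2H)-one | CC#C[C@@](C)(O[Si](CC)(CC)CC)CC[C@H](OC)[C@H](C)[C@H](O[Si](CC)(CC)CC)[C@H](C)[C@H](O[Si](CC)(CC)CC)[C@H]1OC(C)=CC1=O | intermediate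
33 | (2R)-5-methyl-2-[(1S,2S,3S,4S,5S,8S,9Z)-5-methoxy-2,4,8-trimethyl-10-(4,4,5,5-tetramethyl-1,3,2-dioxaborolan-2-yl)-1,3,8-tris[(triethylsilyl)oxy]undec-9-en-1-yl]furan-3(2H)-one | CC1(C)OB(/C(C)=C/[C@@](C)(O[Si](CC)(CC)CC)CC[C@H](OC)[C@H](C)[C@H](O[Si](CC)(CC)CC)[C@H](C)[C@H](O[Si](CC)(CC)CC)[C@H]2OC(C)=CC2=O)OC1(C)C | intermediate
34 | potassium trifluoro[(2Z,4S,7S,8S,9S,10S,11S)-7-methoxy-4,8,10-trimethyl-11-[(2R)-5-methyl-3-oxo-2,3-dihydrofuran-2-yl]-4,9,11-tris[(triethylsilyl)oxy]undec-2-en-2-yl]borate | [K+].F[B-](F)(F)/C(C)=C/[C@@](C)(O[Si](CC)(CC)CC)CC[C@H](OC)[C@H](C)[C@H](O[Si](CC)(CC)CC)[C@H](C)[C@H](O[Si](CC)(CC)CC)[C@H]1OC(C)=CC1=O | intermediate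
35 | (2R)-2-[(2S)-1-[(tert-butyldimethylsilyl)oxy]propan-2-yl]-4-ethyl-2,3-dihydropyrylium (counter-ion: DDQ hydroquinone monoanion) | CCC1=CC=[O+][C@@H]([C@@H](C)CO[Si](C)(C)C(C)(C)C)C1 | intermediate
36 | (2R)-2-[(1S,2S,3S,4S,5S,8S,9E)-10-[(2R,6R)-6-[(2S)-1-[(tert-butyldimethylsilyl)oxy]propan-2-yl]-4-ethyl-5,6-dihydro-2H-pyran-2-yl]-5-methoxy-2,4,8-trimethyl-1,3,8-tris[(triethylsilyl)oxy]undec-9-en-1-yl]-5-methylfuran-3(2H)-one | CCC1=C[C@H](/C(C)=C/[C@@](C)(O[Si](CC)(CC)CC)CC[C@H](OC)[C@H](C)[C@H](O[Si](CC)(CC)CC)[C@H](C)[C@H](O[Si](CC)(CC)CC)[C@H]2OC(C)=CC2=O)O[C@@H]([C@@H](C)CO[Si](C)(C)C(C)(C)C)C1 | intermediate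
37 | (2R)-2-[(1S,2S,3R,4R,5S,8S,9E)-10-[(2R,6R)-4-ethyl-6-[(2S)-1-hydroxypropan-2-yl]-5,6-dihydro-2H-pyran-2-yl]-1,3,8-trihydroxy-5-methoxy-2,4,8-trimethylundec-9-en-1-yl]-5-methylfuran-3(2H)-one | CCC1=C[C@H](/C(C)=C/[C@@](C)(O)CC[C@H](OC)[C@H](C)[C@H](O)[C@H](C)[C@H](O)[C@H]2OC(C)=CC2=O)O[C@@H]([C@@H](C)CO)C1 | intermediate
38 | (2R)-2-[(2R,6R)-4-ethyl-6-[(2E,4S,7S,8R,9R,10S,11S)-4,9,11-trihydroxy-7-methoxy-4,8,10-trimethyl-11-[(2R)-5-methyl-3-oxo-2,3-dihydrofuran-2-yl]undec-2-en-2-yl]-3,6-dihydro-2H-pyran-2-yl]propanal | CCC1=C[C@H](/C(C)=C/[C@@](C)(O)CC[C@H](OC)[C@H](C)[C@H](O)[C@H](C)[C@H](O)[C@H]2OC(C)=CC2=O)O[C@@H]([C@@H](C)C=O)C1 | intermediate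
39 | (2R)-2-[(2R,6R)-4-ethyl-6-[(2E,4S,7S,8R,9R,10S,11S)-4,9,11-trihydroxy-7-methoxy-4,8,10-trimethyl-11-[(2R)-5-methyl-3-oxo-2,3-dihydrofuran-2-yl]undec-2-en-2-yl]-3,6-dihydro-2H-pyran-2-yl]propanoic acid | CCC1=C[C@H](/C(C)=C/[C@@](C)(O)CC[C@H](OC)[C@H](C)[C@H](O)[C@H](C)[C@H](O)[C@H]2OC(C)=CC2=O)O[C@@H]([C@@H](C)C(=O)O)C1 | target

## Step count and risks

Total step count: 20. Longest linear sequence: 15 steps (steps 4–11, then 14–20, from pent-3-yn-2-one).

The three steps most likely to fail: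

**Step 18 (the proposed new oxidative C–H alkenylation).** The non-aromatic ion 35 may decompose before capture, or DDQ may over-oxidise the bis-allylic product 36. The fallback sets out from 7 and separates oxidation from C–C bond formation. DDQ oxidation of 7 in CH2Cl2 containing methanol gives the mixed methyl acetal tert-butyl{[(2S)-2-[(2R)-4-ethyl-6-methoxy-3,6-dihydro-2H-pyran-2-yl]propyl]oxy}dimethylsilane F1 as an anomer mixture, which is isolated. F1 is then ionised with BF3·OEt2 in MeCN at −40 °C in the presence of 34. This is a Ferrier-type C-glycosylation of an allylic acetal with a potassium alkenyltrifluoroborate, both known reaction types with the same trans preference, and it comes back to the route at 36.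

**Step 11 (L-proline cross-aldol).** The catalyst must override the Felkin preference of the α-methyl aldehyde 19, and 19 can epimerise or lose methanol under amine catalysis. The fallback sets out from 19 and replaces the enamine aldol by a crotylation and cleavage sequence. NaBH4 reduces 19 to (2R,3S,6S)-3-methoxy-2,6-dimethyl-6-[(triethylsilyl)oxy]non-7-yn-1-ol F2. Iridium-catalysed transfer-hydrogenative anti-crotylation from the alcohol oxidation level (α-methylallyl acetate, [Ir(cod)Cl]2, (R)-SEGPHOS, 4-cyano-3-nitrobenzoic acid, Cs2CO3, THF, 60 °C) is strongly catalyst-controlled and gives (3R,4R,5R,6S,9S)-6-methoxy-3,5,9-trimethyl-9-[(triethylsilyl)oxy]dodec-1-en-10-yn-4-ol F3. TESOTf/2,6-lutidine then gives (3R,4R,5S,6S,9S)-6-methoxy-3,5,9-trimethyl-4,9-bis[(triethylsilyl)oxy]dodec-1-en-10-yne F4, and ozonolysis with PPh3 work-up comes back to the route at 22.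

**Step 3 (IDPi hetero-Diels–Alder).** The catalyst has to give the anti product against the weak intrinsic bias of the α-chiral aldehyde, and the strong acid may cause ene or Prins side reactions or diene oligomerisation. The fallback sets out from 6 and builds the same ring by allylation, etherification and metathesis. Chiral phosphoric acid-catalysed allylboration of 6 with 4,4,5,5-tetramethyl-2-(2-methylidenebutyl)-1,3,2-dioxaborolane gives (2S,3R)-1-[(tert-butyldimethylsilyl)oxy]-2-methyl-5-methylideneheptan-3-ol F5. O-Allylation (NaH, allyl bromide, THF) gives tert-butyl{[(2S,3R)-2-methyl-5-methylidene-3-(prop-2-en-1-yloxy)heptyl]oxy}dimethylsilane F6. Ring-closing metathesis with the second-generation Grubbs catalyst RuCl2(H2IMes)(PCy3)(=CHPh) in CH2Cl2 at 40 °C forms the trisubstituted ring alkene and comes back to the route at 7.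

## Further compounds

F1 | step 18 | tert-butyl{[(2S)-2-[(2R)-4-ethyl-6-methoxy-3,6-dihydro-2H-pyran-2-yl]propyl]oxy}dimethylsilane (anomer mixture) | CCC1=CC(OC)O[C@@H]([C@@H](C)CO[Si](C)(C)C(C)(C)C)C1
F2 | step 11 | (2R,3S,6S)-3-methoxy-2,6-dimethyl-6-[(triethylsilyl)oxy]non-7-yn-1-ol | CC#C[C@@](C)(O[Si](CC)(CC)CC)CC[C@H](OC)[C@H](C)CO
F3 | step 11 | (3R,4R,5R,6S,9S)-6-methoxy-3,5,9-trimethyl-9-[(triethylsilyl)oxy]dodec-1-en-10-yn-4-ol | CC#C[C@@](C)(O[Si](CC)(CC)CC)CC[C@H](OC)[C@H](C)[C@H](O)[C@H](C)C=C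
F4 | step 11 | (3R,4R,5S,6S,9S)-6-methoxy-3,5,9-trimethyl-4,9-bis[(triethylsilyl)oxy]dodec-1-en-10-yne | CC#C[C@@](C)(O[Si](CC)(CC)CC)CC[C@H](OC)[C@H](C)[C@H](O[Si](CC)(CC)CC)[C@H](C)C=C
F5 | step 3 | (2S,3R)-1-[(tert-butyldimethylsilyl)oxy]-2-methyl-5-methylideneheptan-3-ol | O[C@@H]([C@@H](C)CO[Si](C)(C)C(C)(C)C)CC(=C)CC
F6 | step 3 | tert-butyl{[(2S,3R)-2-methyl-5-methylidene-3-(prop-2-en-1-yloxy)heptyl]oxy}dimethylsilane | C=CCO[C@@H]([C@@H](C)CO[Si](C)(C)C(C)(C)C)CC(=C)CC
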